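**Retrosynthetic overview**

Numbering: C1 (fusion C–CH3), C2, C3, C4 (isopropyl), C5 (fusion C–OH), C6, C7 (ester carbinol), C8(CH3)=C9, C10; ring A = C1–C5, ring B = C1, C5–C10.
Ring A carries only two unfunctionalised methylenes, C2 and C3, between quaternary C1 and the C4 stereocentre, so it is closed last as a C2=C3 cyclopentene by metathesis of a vinyl group on C1 with a vinyl group on C4; diimide, desilylation and C7 acylation follow.
The diene comes from a cis-fused δ-lactone (O–C2–C1–C5–C4–C3=O) by reduction, double oxidation and double methylenation; the lactone comes from a samarium Reformatsky closure of a 2-bromo-3-methylbutanoate tethered through the C2 oxygen onto the C5 ketone, which sets C4 and C5.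
Ring B is made by metathesis at C8=C9 of the methacrolein aldol adduct (C7) of a methyl ketone whose quaternary C1 is set by double Fráter–Seebach alkylation of ethyl (S)-3-hydroxybutanoate.
Ring order: ring B (step 8), temporary lactone (step 11, opened in step 13), ring A (step 16).

Key step: step 16

Assumption: (−)-Ipc2BCl (from (+)-α-pinene) is taken to direct a methyl ketone enol borinate to the Re face of an α-branched enal; if the sense is the reverse, (+)-Ipc2BCl is used in step 6 and nothing else changes.

**Route**

Step 1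
Reactants: 1 ethyl (3S)-3-hydroxybutanoate; 2 allyl bromide
Product: 4 ethyl (2S,3S)-3-hydroxy-2-(prop-2-en-1-yl)butanoate, via dilithium alkoxide enolate 3 (not isolated)
Conditions: LiN(iPr)2 (2.2 equiv), THF, −78 → −20 °C; 2, DMPU, −78 → 0 °C; aq. work-up
Reagents that add atoms: allyl bromide 2, C=CCBr
Why: Fráter–Seebach alkylation: the chelated dilithium alkoxide enolate is alkylated on the face opposite the carbinol methyl group, which should give the anti (2S,3S) product.

Step 2
Reactants: 4 ethyl (2S,3S)-3-hydroxy-2-(prop-2-en-1-yl)butanoate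
Product: 6 ethyl (2R,3S)-3-hydroxy-2-methyl-2-(prop-2-en-1-yl)butanoate, via dilithium alkoxide enolate 5 (not isolated)
Conditions: LiN(iPr)2 (2.2 equiv), THF, −78 → −20 °C; MeI, DMPU, −78 → 0 °C; aq. work-up
Reagents that add atoms: methyl iodide, CI
Why: Second Fráter–Seebach alkylation: the chelated tetrasubstituted enolate is again attacked anti to the carbinol methyl, so methyl enters where allyl entered in step 1 and the quaternary centre (C1 of the target) is set; the minor epimer is removed by chromatography here, before the carbinol centre is erased in step 5.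

Step 3
Reactants: 6 ethyl (2R,3S)-3-hydroxy-2-methyl-2-(prop-2-en-1-yl)butanoate
Product: 7 (2S,3S)-2-methyl-2-(prop-2-en-1-yl)butane-1,3-diol
Conditions: LiAlH4, Et2O, 0 °C → rt
Reagents that add atoms: none
Why: Hydride reduction of the ester to the primary alcohol (future C2); no stereocentre is touched.

Step 4
Reactants: 7 (2S,3S)-2-methyl-2-(prop-2-en-1-yl)butane-1,3-diol
Product: 8 (2S,3S)-3-methyl-3-{[(triethylsilyl)oxy]methyl}hex-5-en-2-ol
Conditions: Et3SiCl (1.05 equiv), imidazole, CH2Cl2, −78 → −20 °C
Reagents that add atoms: chlorotriethylsilane, CC[Si](Cl)(CC)CC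
Why: Chemoselective silylation: the primary hydroxyl should react well ahead of the secondary hydroxyl flanked by the quaternary carbon.

Step 5
Reactants: 8 (2S,3S)-3-methyl-3-{[(triethylsilyl)oxy]methyl}hex-5-en-2-ol
Product: 9 (3S)-3-methyl-3-{[(triethylsilyl)oxy]methyl}hex-5-en-2-one
Conditions: Dess–Martin periodinane, CH2Cl2, rt
Reagents that add atoms: none
Why: Dess–Martin oxidation of the secondary alcohol gives the C5 methyl ketone; the auxiliary carbinol centre is erased and the quaternary centre cannot epimerise.

Step 6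
Reactants: 9 (3S)-3-methyl-3-{[(triethylsilyl)oxy]methyl}hex-5-en-2-one; 10 methacrolein
Product: 12 (3R,6S)-3-hydroxy-2,6-dimethyl-6-{[(triethylsilyl)oxy]methyl}nona-1,8-dien-5-one, via diisopinocampheylboron enolate 11 (not isolated)
Conditions: (−)-Ipc2BCl, Et3N, Et2O, 0 °C; 10, −78 → −20 °C; H2O2, MeOH, pH 7 buffer
Reagents that add atoms: methacrolein 10, CC(=C)C=O
Why: Paterson boron aldol of a methyl ketone: only the methyl side can enolise, the enol borinate adds through a cyclic transition state, and the isopinocampheyl ligands (reagent control) should direct it to the Re face of the enal to set C7 as R; the C7 epimer is a diastereomer and is removed by chromatography.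

Step 7
Reactants: 12 (3R,6S)-3-hydroxy-2,6-dimethyl-6-{[(triethylsilyl)oxy]methyl}nona-1,8-dien-5-one
Product: 13 (3R,6S)-3-[(tert-butyldimethylsilyl)oxy]-2,6-dimethyl-6-{[(triethylsilyl)oxy]methyl}nona-1,8-dien-5-one
Conditions: tBuMe2SiOTf, 2,6-lutidine, CH2Cl2, −78 °C
Reagents that add atoms: tert-butyldimethylsilyl triflate, CC(C)(C)[Si](C)(C)OS(=O)(=O)C(F)(F)F
Why: O-silylation of the secondary allylic alcohol is much faster than enol silylation of the ketone at −78 °C and blocks retro-aldol and dehydration.

Step 8
Reactants: 13 (3R,6S)-3-[(tert-butyldimethylsilyl)oxy]-2,6-dimethyl-6-{[(triethylsilyl)oxy]methyl}nona-1,8-dien-5-one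
Product: 14 (2S,6R)-6-[(tert-butyldimethylsilyl)oxy]-2,5-dimethyl-2-{[(triethylsilyl)oxy]methyl}cyclohept-4-en-1-one (ring B ketone)
Conditions: (H2IMes)(PCy3)Cl2Ru=CHPh (second-generation Grubbs catalyst, 5 mol %), CH2Cl2 (5 mM), 40 °C
Reagents that add atoms: none
Why: Ring-closing metathesis: ruthenium loads on the monosubstituted allyl terminus and closes onto the 1,1-disubstituted alkene to give the seven-membered ring with the trisubstituted C8=C9 alkene, helped by the quaternary C1; no stereocentre is formed.

Step 9
Reactants: 14 ring B ketone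
Product: 15 (2S,6R)-6-[(tert-butyldimethylsilyl)oxy]-2-(hydroxymethyl)-2,5-dimethylcyclohept-4-en-1-one
Conditions: PPTS, MeOH/CH2Cl2, 0 °C
Reagents that add atoms: none
Why: Acid-catalysed methanolysis cleaves the primary triethylsilyl ether far faster than the secondary tert-butyldimethylsilyl ether.

Step 10
Reactants: 15 (2S,6R)-6-[(tert-butyldimethylsilyl)oxy]-2-(hydroxymethyl)-2,5-dimethylcyclohept-4-en-1-one; 16 2-bromo-3-methylbutanoic acid (racemic)
Product: 17 [(1S,5R)-5-[(tert-butyldimethylsilyl)oxy]-1,4-dimethyl-7-oxocyclohept-3-en-1-yl]methyl 2-bromo-3-methylbutanoate (both epimers at the bromine-bearing carbon)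
Conditions: DCC, DMAP (cat.), CH2Cl2, 0 °C → rt
Reagents that add atoms: 2-bromo-3-methylbutanoic acid 16, CC(C)C(Br)C(O)=O
Why: Steglich esterification of the primary alcohol installs the tether; the configuration at the bromide carbon is irrelevant because it is lost in step 11.

Step 11
Reactants: 17 bromoester
Product: 19 cis-fused hydroxy lactone, 6-[(tert-butyldimethylsilyl)oxy]-4a-hydroxy-7,9a-dimethyl-4-(propan-2-yl)-4,4a,5,6,9,9a-hexahydro-1H-cyclohepta[c]pyran-3-one with C1–CH3, C5–OH and C4–isopropyl on one face and C7–OSi on the other (target numbering), via samarium enolate 18 (not isolated)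
Conditions: SmI2 (2.5 equiv), THF, −78 °C; aq. work-up
Reagents that add atoms: none
Why: Intramolecular samarium Reformatsky reaction: divalent samarium reduces the α-bromo ester to a trivalent samarium enolate that adds to the C5 ketone through a chair-like transition state bridged by samarium, in which the C2 tether delivers C4 to the face of C5 cis to C2 (cis-fused lactone, as in cis-ketol formation in tethered aldol closures) and the isopropyl group sits equatorial, away from axial C10, which should place it cis to the C5 hydroxyl as in the target.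

Step 12
Reactants: 19 cis-fused hydroxy lactone
Product: 20 triethylsilyl ether of 19 at the C5 oxygen
Conditions: Et3SiOTf, 2,6-lutidine, CH2Cl2, 0 °C → rt
Reagents that add atoms: triethylsilyl triflate, CC[Si](CC)(CC)OS(=O)(=O)C(F)(F)F
Why: A silyl triflate silylates the hindered tertiary alcohol; capping it removes the retro-aldol pathway at the β-hydroxy aldehyde stage of steps 14 and 15.

Step 13
Reactants: 20 silylated lactone
Product: 21 ring B diol: C1 bears CH3 and CH2OH, C5 bears OSiEt3 and the CH(isopropyl)CH2OH group, C7 bears OSi(tBu)Me2, configuration as in 20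
Conditions: LiAlH4, THF, 0 °C
Reagents that add atoms: none
Why: Hydride reduction opens the lactone to the 1,5-diol (C2 and C3 carbinols) without touching the silyl ethers or any stereocentre.

Step 14
Reactants: 21 ring B diol
Product: 23 dialdehyde (C2 and C3 as CHO), via bis(alkoxysulfonium) chloride 22 (not isolated)
Conditions: (COCl)2, DMSO, CH2Cl2, −78 °C; Et3N, −78 → 0 °C
Reagents that add atoms: none
Why: Swern oxidation activates both primary alcohols as alkoxysulfonium salts before base is added, so the dialdehyde forms without passing through a lactol that would be oxidised to the lactone; the low temperature limits epimerisation at C4.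

Step 15
Reactants: 23 dialdehyde
Product: 24 ring B diene: vinyl on C1, CH(isopropyl)CH=CH2 on C5, C5–OSiEt3, C7–OSi(tBu)Me2 (metathesis precursor)
Conditions: Ph3PCH3Br, KOtBu, THF, 0 °C; 23, −78 → 0 °C
Reagents that add atoms: methyltriphenylphosphonium bromide (as its ylide), C[P+](c1ccccc1)(c1ccccc1)c1ccccc1.[Br-]
Why: Double Wittig methylenation: the unstabilised ylide adds to both aldehydes faster than it enolises the α-branched one, and the silyl ether on C5 excludes retro-aldol cleavage.

Step 16
Reactants: 24 ring B diene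
Product: 25 bicyclic C2=C3 cyclopentene: 3a-triethylsilyloxy-5-(tert-butyldimethylsilyloxy)-6,8a-dimethyl-3-(propan-2-yl)-3,3a,4,5,8,8a-hexahydroazulene with all four stereocentres of the target
Conditions: (H2IMes)(PCy3)Cl2Ru=CHPh (second-generation Grubbs catalyst, 5–10 mol %), toluene (2 mM), 80 °C
Reagents that add atoms: none
Why: The ruthenium benzylidene exchanges onto one terminal vinyl group, the new alkylidene adds to the second vinyl group in a [2+2] step to a ruthenacyclobutane, and cycloreversion gives the C2=C3 alkene while ethylene escapes and drives the closure. The closest known reaction type is ring-closing metathesis of hepta-1,6-dienes to cyclopentenes that bear a quaternary allylic carbon. Ring A closes as a five-membered carbocycle by joining the two vinyl carbons across the C1–C5 bond, and its fusion to ring B is cis because both vinyl-bearing groups already sit on the same face of ring B. No stereocentre is formed; C1, C4, C5 and C7 are carried through unchanged. The step needs chemoselectivity for the two monosubstituted alkenes over the trisubstituted C8=C9 alkene, which the far lower reactivity of an unstrained trisubstituted ring alkene secures, since engaging it would also give strained bridged rings. It also needs ring closure over oligomerisation, which high dilution and the cis geometry fixed in step 11 secure, while heating in toluene answers slow initiation at the two hindered allylic positions.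

Step 17
Reactants: 25 bicyclic cyclopentene
Product: 26 bis-silyl ether of the saturated ring A diol: 3a-triethylsilyloxy-5-(tert-butyldimethylsilyloxy)-6,8a-dimethyl-3-(propan-2-yl)-1,2,3,3a,4,5,8,8a-octahydroazulene
Conditions: 2-nitrobenzenesulfonylhydrazide, Et3N, CH2Cl2, rt
Reagents that add atoms: none
Why: Diimide reduction: concerted syn transfer of H2 discriminates strongly by substitution, so the cis-disubstituted cyclopentene should be reduced while the trisubstituted C8=C9 alkene stays.

Step 18
Reactants: 26 bis-silyl ether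
Product: 27 (3R,3aS,5R,8aR)-6,8a-dimethyl-3-(propan-2-yl)-1,2,3,3a,4,5,8,8a-octahydroazulene-3a,5-diol
Conditions: Bu4NF, THF, rt → 50 °C
Reagents that add atoms: none
Why: Fluoride cleaves both silyl ethers and frees the C7 and C5 hydroxyls.

Step 19
Reactants: 27 diol; 28 3,4-dimethoxybenzoyl chloride
Product: 29 (3R,3aS,5R,8aR)-3a-hydroxy-6,8a-dimethyl-3-(propan-2-yl)-1,2,3,3a,4,5,8,8a-octahydroazulen-5-yl 3,4-dimethoxybenzoate (target)
Conditions: Et3N, DMAP (cat.), CH2Cl2, 0 °C → rt
Reagents that add atoms: 3,4-dimethoxybenzoyl chloride 28, COc1ccc(cc1OC)C(Cl)=O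
Why: DMAP-catalysed acylation takes the secondary allylic C7 hydroxyl; the tertiary ring-fusion hydroxyl is too hindered to react.

**Compound list**

1 | ethyl (3S)-3-hydroxybutanoate | CCOC(=O)C[C@H](C)O | starting material
2 | allyl bromide | C=CCBr | starting material
3 | dilithium alkoxide enolate of 1 | CCO/C(O[Li])=C/[C@H](C)O[Li] | intermediate (not isolated)
4 | ethyl (2S,3S)-3-hydroxy-2-(prop-2-en-1-yl)butanoate | CCOC(=O)[C@@H](CC=C)[C@H](C)O | intermediate
5 | dilithium alkoxide enolate of 4 | CCO/C(O[Li])=C(\CC=C)[C@H](C)O[Li] | intermediate (not isolated)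
6 | ethyl (2R,3S)-3-hydroxy-2-methyl-2-(prop-2-en-1-yl)butanoate | CCOC(=O)[C@](C)(CC=C)[C@H](C)O | intermediate
7 | (2S,3S)-2-methyl-2-(prop-2-en-1-yl)butane-1,3-diol | OC[C@](C)(CC=C)[C@H](C)O | intermediate
8 | (2S,3S)-3-methyl-3-{[(triethylsilyl)oxy]methyl}hex-5-en-2-ol | CC[Si](CC)(CC)OC[C@](C)(CC=C)[C@H](C)O | intermediate
9 | (3S)-3-methyl-3-{[(triethylsilyl)oxy]methyl}hex-5-en-2-one | CC[Si](CC)(CC)OC[C@](C)(CC=C)C(C)=O | intermediate
10 | methacrolein | CC(=C)C=O | starting material
11 | diisopinocampheylboron enolate of 9 | CC[Si](CC)(CC)OC[C@](C)(CC=C)C(=C)OB([C@@H]1C[C@@H]2C[C@H]([C@H]1C)C2(C)C)[C@@H]1C[C@@H]2C[C@H]([C@H]1C)C2(C)C | intermediate (not isolated)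
12 | (3R,6S)-3-hydroxy-2,6-dimethyl-6-{[(triethylsilyl)oxy]methyl}nona-1,8-dien-5-one | CC[Si](CC)(CC)OC[C@](C)(CC=C)C(=O)C[C@@H](O)C(C)=C | intermediate
13 | (3R,6S)-3-[(tert-butyldimethylsilyl)oxy]-2,6-dimethyl-6-{[(triethylsilyl)oxy]methyl}nona-1,8-dien-5-one | CC[Si](CC)(CC)OC[C@](C)(CC=C)C(=O)C[C@@H](O[Si](C)(C)C(C)(C)C)C(C)=C | intermediate
14 | (2S,6R)-6-[(tert-butyldimethylsilyl)oxy]-2,5-dimethyl-2-{[(triethylsilyl)oxy]methyl}cyclohept-4-en-1-one | CC[Si](CC)(CC)OC[C@]1(C)CC=C(C)[C@H](O[Si](C)(C)C(C)(C)C)CC1=O | intermediate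
15 | (2S,6R)-6-[(tert-butyldimethylsilyl)oxy]-2-(hydroxymethyl)-2,5-dimethylcyclohept-4-en-1-one | OC[C@]1(C)CC=C(C)[C@H](O[Si](C)(C)C(C)(C)C)CC1=O | intermediate
16 | 2-bromo-3-methylbutanoic acid (racemic) | CC(C)C(Br)C(O)=O | starting material
17 | [(1S,5R)-5-[(tert-butyldimethylsilyl)oxy]-1,4-dimethyl-7-oxocyclohept-3-en-1-yl]methyl 2-bromo-3-methylbutanoate | CC(C)C(Br)C(=O)OC[C@]1(C)CC=C(C)[C@H](O[Si](C)(C)C(C)(C)C)CC1=O | intermediate
18 | trivalent samarium enolate of 17 | CC(C)C=C(O[Sm](I)I)OC[C@]1(C)CC=C(C)[C@H](O[Si](C)(C)C(C)(C)C)CC1=O | intermediate (not isolated)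
19 | cis-fused hydroxy lactone (C1–CH3, C5–OH, C4–isopropyl cis; C7–OSi trans to C5–OH) | CC(C)[C@H]1C(=O)OC[C@]2(C)CC=C(C)[C@H](O[Si](C)(C)C(C)(C)C)C[C@@]21O | intermediate
20 | C5 triethylsilyl ether of 19 | CC(C)[C@H]1C(=O)OC[C@]2(C)CC=C(C)[C@H](O[Si](C)(C)C(C)(C)C)C[C@@]21O[Si](CC)(CC)CC | intermediate
21 | ring B diol (C2 and C3 as CH2OH) | OC[C@H](C(C)C)[C@@]1(O[Si](CC)(CC)CC)C[C@@H](O[Si](C)(C)C(C)(C)C)C(C)=CC[C@@]1(C)CO | intermediate
22 | bis(alkoxysulfonium) chloride of 21 | C[S+](C)OC[C@H](C(C)C)[C@@]1(O[Si](CC)(CC)CC)C[C@@H](O[Si](C)(C)C(C)(C)C)C(C)=CC[C@@]1(C)CO[S+](C)C.[Cl-].[Cl-] | intermediate (not isolated)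
23 | ring B dialdehyde (C2 and C3 as CHO) | O=C[C@H](C(C)C)[C@@]1(O[Si](CC)(CC)CC)C[C@@H](O[Si](C)(C)C(C)(C)C)C(C)=CC[C@@]1(C)C=O | intermediate
24 | ring B diene with vinyl groups on C1 and C4 (metathesis precursor) | C=C[C@H](C(C)C)[C@@]1(O[Si](CC)(CC)CC)C[C@@H](O[Si](C)(C)C(C)(C)C)C(C)=CC[C@@]1(C)C=C | intermediate
25 | bicyclic C2=C3 cyclopentene (metathesis product) | CC(C)(C)[Si](C)(C)O[C@@H]1C[C@]2(O[Si](CC)(CC)CC)[C@@H](C(C)C)C=C[C@]2(C)CC=C1C | intermediate
26 | bis-silyl ether with saturated ring A | CC(C)(C)[Si](C)(C)O[C@@H]1C[C@]2(O[Si](CC)(CC)CC)[C@@H](C(C)C)CC[C@]2(C)CC=C1C | intermediate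
27 | (3R,3aS,5R,8aR)-6,8a-dimethyl-3-(propan-2-yl)-1,2,3,3a,4,5,8,8a-octahydroazulene-3a,5-diol | O[C@@H]1C[C@]2(O)[C@@H](C(C)C)CC[C@]2(C)CC=C1C | intermediate
28 | 3,4-dimethoxybenzoyl chloride | COc1ccc(cc1OC)C(Cl)=O | starting material
29 | (3R,3aS,5R,8aR)-3a-hydroxy-6,8a-dimethyl-3-(propan-2-yl)-1,2,3,3a,4,5,8,8a-octahydroazulen-5-yl 3,4-dimethoxybenzoate | COc1ccc(C(=O)O[C@@H]2C[C@]3(O)[C@@H](C(C)C)CC[C@]3(C)CC=C2C)cc1OC | target

**Step count and risks**

Total step count: 19. Longest linear sequence: 19 steps (fully linear from 1).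

Steps most likely to fail:

1. Step 11 (samarium Reformatsky closure). The risk is poor facial selectivity at C4: if the enolate closes through a non-chelated or boat arrangement, the isopropyl group ends up trans to the C5 oxygen. The fallback sets C4 by enolate protonation and not in the C–C bond formation. It sets out from bromoester 17, whose closure would then give the C4-epimeric hydroxy lactone F1. Et3SiOTf and 2,6-lutidine would convert it to the C4-epimeric silylated lactone F2. LiN(iPr)2 in THF at −78 °C would form the lactone lithium enolate F3. Kinetic protonation with 2,6-di-tert-butyl-4-methylphenol, expected anti to the pseudoaxial silyloxy group on C5, comes back to the route at 20.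

2. Step 6 (boron aldol). The risk is poor facial selectivity on the aldehyde, since the hindered methyl ketone offers no substrate bias and reagent control alone sets C7.

3. Step 16 (ring A metathesis). The risk is slow initiation at two hindered vinyl groups, one on quaternary C1 and one on C4 next to the silylated C5, leading to incomplete closure or intermolecular coupling. The fallback forms C2=C3 by carbonyl coupling and not by olefin metathesis. It sets out from dialdehyde 23 and skips step 15: intramolecular McMurry coupling with low-valent titanium (TiCl3, Zn–Cu couple, DME, reflux, slow addition) joins the two aldehyde carbons directly as the ring alkene and comes back to the route at 25.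

**Further compounds**

F1 | step 11 | C4-epimeric hydroxy lactone | CC(C)[C@@H]1C(=O)OC[C@]2(C)CC=C(C)[C@H](O[Si](C)(C)C(C)(C)C)C[C@@]21O
F2 | step 11 | C4-epimeric silylated lactone | CC(C)[C@@H]1C(=O)OC[C@]2(C)CC=C(C)[C@H](O[Si](C)(C)C(C)(C)C)C[C@@]21O[Si](CC)(CC)CC
F3 | step 11 | lactone lithium enolate | CC(C)C1=C(O[Li])OC[C@]2(C)CC=C(C)[C@H](O[Si](C)(C)C(C)(C)C)C[C@@]21O[Si](CC)(CC)CC
F0 | step 16 | none | none
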